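**Plan**
- Retrosynthesis: the side-chain ketone is taken back to a secondary carbinol and the enone to a 3-ethoxy-enone (Stork–Danheiser). The ring bonds Cα–C(=O) and allylic CH2–C(OH) are then cut together, which removes an acetone-type C3 unit (α-CH, β-CH, allylic CH2).
- Enabling feature: the carbinol carbon is β to both carbonyls. The ring C=O carbon, the ring CH2 next to it, the carbinol carbon, the side-chain CH2 and the side-chain C–O carbon therefore fit, with one oxygen, into a 2,3-dihydro-4H-pyran-4-one. In it the future carbinol carbon is a ketone and the future ring carbonyl carbon is a ketene-acetal carbon, a 1,3-dielectrophile without an acidic CH2 between the two sites.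
- Forward: the oxane ring is made first (aldehyde plus silyloxydiene). The carbocycle is then built across its 1,3-diaxial positions in one operation (2-oxabicyclo[3.3.1]nonane). The oxane is opened by β-elimination, the carbonyl is transposed and the side-chain carbinol is oxidised.
- The two bonds are a Claisen-type bond at the carboxyl-level carbon and an aldol-type bond at the ketone, followed by reduction and dehydration at the β-carbon, which is polyketide logic.
- Stereochemistry: one centre (pyranone C2) comes from a catalytic asymmetric cyclocondensation. It is relayed to the quaternary carbinol by axial addition and bridging, and is erased by the last oxidation.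

Key step: step 6

Assumption: the target is the (5S) enantiomer encoded by the SMILES; (S)-BINOL is assigned to Si-face attack on aldehyde 2 by analogy with related BINOL–Ti(OiPr)4 aldehyde additions, and the antipodal ligand is to be used if a model run shows the opposite sense.

**Step 1**
Reactants: 1 (9Z,12Z)-octadeca-9,12-dien-1-ol (linoleyl alcohol)
Product: 2 (9Z,12Z)-octadeca-9,12-dienal
Conditions: Dess–Martin periodinane, NaHCO3, CH2Cl2, 0 °C to rt
Reagents that add atoms: none
Why: Dess–Martin oxidation of a primary alcohol should stop at the aldehyde and leave the skipped (Z,Z)-diene untouched; no stereocentre is formed.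

**Step 2**
Reactants: 3 1,1-diethoxyethene (2 equiv); 4 acetyl chloride
Product: 5 4,4-diethoxybut-3-en-2-one
Conditions: Et2O, 0 °C to rt
Reagents that add atoms: none
Why: C-acylation of an electron-rich ketene acetal by an acid chloride, with the second equivalent of ketene acetal taking up HCl, should give the push–pull acylketene acetal.

**Step 3**
Reactants: 5 4,4-diethoxybut-3-en-2-one
Product: 6 1,1-diethoxy-3-(trimethylsilyloxy)buta-1,3-diene
Conditions: LiN(iPr)2, THF, −78 °C; then Me3SiCl
Reagents that add atoms: chlorotrimethylsilane, C[Si](C)(C)Cl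
Why: the methyl group is the only enolisable position, so kinetic deprotonation and O-silylation should give the 2-silyloxydiene cleanly.

**Step 4**
Reactants: 2 (9Z,12Z)-octadeca-9,12-dienal; 6 1,1-diethoxy-3-(trimethylsilyloxy)buta-1,3-diene
Product: 8 (2R)-6-ethoxy-2-[(8Z,11Z)-heptadeca-8,11-dien-1-yl]-2,3-dihydro-4H-pyran-4-one, via silyloxy dihydropyran cycloadduct 7 (not isolated)
Conditions: Ti(OiPr)4 (10 mol %), (S)-BINOL (20 mol %), 4 Å molecular sieves, Et2O, −20 °C; then CF3CO2H (cat.), CH2Cl2, 0 °C
Reagents that add atoms: none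
Why: a chiral Lewis acid catalysed Mukaiyama aldol/hetero-Diels–Alder cyclocondensation followed by acid-induced loss of ethoxytrimethylsilane should give the dihydropyranone, the ligand-controlled Si-face attack on the aldehyde setting the (R) centre.

**Step 5**
Reactants: 9 1-bromo-2,2-dimethoxypropane
Product: 10 3-bromo-2-methoxyprop-1-ene
Conditions: iPr2NEt·TsOH (cat.), 150–190 °C, distillation of methanol
Reagents that add atoms: none
Why: acid-catalysed thermal elimination of methanol from a ketal (ketal-to-enol-ether pyrolysis) should give the allylic bromide.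

**Step 6**
Reactants: 8 (2R)-6-ethoxy-2-[(8Z,11Z)-heptadeca-8,11-dien-1-yl]-2,3-dihydro-4H-pyran-4-one; 10 3-bromo-2-methoxyprop-1-ene
Product: 12 (1S,3R,5R)-1-ethoxy-3-[(8Z,11Z)-heptadeca-8,11-dien-1-yl]-5-hydroxy-2-oxabicyclo[3.3.1]nonan-7-one, via bromozinc alkoxide adduct 11 (not isolated)
Conditions: Zn (activated dust), THF, 0 °C; then pyridinium p-toluenesulfonate (1.5 equiv), CH2Cl2, −40 to 0 °C; aq. NaHCO3
Reagents that add atoms: water, O
Why: Proposed new method: the 2-methoxyallylzinc reagent formed in the flask should add 1,2 to the vinylogous-carbonate carbonyl of 8 (first bond, allyl CH2 to the carbinol carbon), and on acidification the cyclic ketene acetal should be protonated at its β-carbon to a 2-ethoxyoxan-2-ylium ion that is captured by the terminal carbon of the pendant enol ether (second bond), the resulting methyl oxocarbenium ion being hydrolysed to the ketone on work-up. The closest known reaction types are the 1,2-addition of allylic organometallics to 3-alkoxyenones (first half of a Stork–Danheiser sequence) and the acid-catalysed addition of enol ethers to orthoester-derived dialkoxycarbenium ions (Müller–Cunradi–Pieroh/Mukaiyama type); triggering the second by protonation of a ketene acetal is the untested element. The carbocycle closes in a 6-(enolendo)-exo-trig mode across the 1,3-diaxial positions of the oxane, giving the 2-oxabicyclo[3.3.1]nonane. The carbinol centre is set in the addition by axial attack on the half-chair of 8, anti to the pseudo-equatorial C2 chain; only this diastereomer can bridge, and the ketal bridgehead configuration follows from the ring fusion. The step needs 1,2- rather than 1,4-addition (hard allylzinc, deactivated acetal carbon), C-protonation of the ketene acetal rather than ionisation of the tertiary allylic alcohol (buffered pyridinium acid, low temperature), and lasting differentiation of ketal and ketone carbons (the bridgehead ketal cannot eliminate toward the one-carbon bridge, which also blocks aromatisation).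

**Step 7**
Reactants: 12 (1S,3R,5R)-1-ethoxy-3-[(8Z,11Z)-heptadeca-8,11-dien-1-yl]-5-hydroxy-2-oxabicyclo[3.3.1]nonan-7-one
Product: 13 (5S)-3-ethoxy-5-hydroxy-5-[(2R,10Z,13Z)-2-hydroxynonadeca-10,13-dien-1-yl]cyclohex-2-en-1-one
Conditions: DBU (0.2 equiv), CH2Cl2, 0 °C to rt
Reagents that add atoms: none
Why: the ring oxygen is axial on the carbocycle and β to the ketone, so E1cB opening through the C8 enolate should expel it (loss of ethoxide would give a bridgehead alkene) and give the vinylogous ester with both stereocentres untouched.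

**Step 8**
Reactants: 13 (5S)-3-ethoxy-5-hydroxy-5-[(2R,10Z,13Z)-2-hydroxynonadeca-10,13-dien-1-yl]cyclohex-2-en-1-one
Product: 15 (5S)-5-hydroxy-5-[(2R,10Z,13Z)-2-hydroxynonadeca-10,13-dien-1-yl]cyclohex-2-en-1-one, via ethoxy allylic alcohol 14 (not isolated)
Conditions: iBu2AlH (4 equiv), THF, −78 °C; then 1 M aq. HCl, THF, 0 °C
Reagents that add atoms: water, O
Why: Stork–Danheiser transposition, in which 1,2-reduction of the vinylogous ester and mild acid hydrolysis of the 3-ethoxy allylic alcohol should place the carbonyl on the ethoxy-bearing carbon and the alkene toward the former carbonyl carbon, without touching the tertiary carbinol.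

**Step 9**
Reactants: 15 (5S)-5-hydroxy-5-[(2R,10Z,13Z)-2-hydroxynonadeca-10,13-dien-1-yl]cyclohex-2-en-1-one
Product: 16 (5S)-5-hydroxy-5-[(10Z,13Z)-2-oxononadeca-10,13-dien-1-yl]cyclohex-2-en-1-one (target)
Conditions: Dess–Martin periodinane, NaHCO3, CH2Cl2, 0 °C
Reagents that add atoms: none
Why: Dess–Martin oxidation should convert the secondary carbinol into the ketone while the tertiary alcohol cannot be oxidised, erasing the relay stereocentre and leaving the (S) quaternary carbinol.

**Compound list**
1 | (9Z,12Z)-octadeca-9,12-dien-1-ol (linoleyl alcohol) | OCCCCCCCC/C=C\C/C=C\CCCCC | starting material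
2 | (9Z,12Z)-octadeca-9,12-dienal | O=CCCCCCCC/C=C\C/C=C\CCCCC | intermediate
3 | 1,1-diethoxyethene (ketene diethyl acetal) | C=C(OCC)OCC | starting material
4 | acetyl chloride | CC(=O)Cl | starting material
5 | 4,4-diethoxybut-3-en-2-one | CC(=O)C=C(OCC)OCC | intermediate
6 | 1,1-diethoxy-3-(trimethylsilyloxy)buta-1,3-diene | C=C(O[Si](C)(C)C)C=C(OCC)OCC | intermediate
7 | (6R)-2,2-diethoxy-6-[(8Z,11Z)-heptadeca-8,11-dien-1-yl]-4-(trimethylsilyloxy)-5,6-dihydro-2H-pyran | CCOC1(OCC)C=C(O[Si](C)(C)C)C[C@@H](CCCCCCC/C=C\C/C=C\CCCCC)O1 | intermediate (not isolated)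
8 | (2R)-6-ethoxy-2-[(8Z,11Z)-heptadeca-8,11-dien-1-yl]-2,3-dihydro-4H-pyran-4-one | CCOC1=CC(=O)C[C@@H](CCCCCCC/C=C\C/C=C\CCCCC)O1 | intermediate
9 | 1-bromo-2,2-dimethoxypropane | COC(C)(CBr)OC | starting material
10 | 3-bromo-2-methoxyprop-1-ene (2-methoxyallyl bromide) | COC(=C)CBr | intermediate
11 | bromozinc (2R,4R)-6-ethoxy-2-[(8Z,11Z)-heptadeca-8,11-dien-1-yl]-4-(2-methoxyprop-2-en-1-yl)-3,4-dihydro-2H-pyran-4-olate | CCOC1=C[C@](O[Zn]Br)(CC(OC)=C)C[C@@H](CCCCCCC/C=C\C/C=C\CCCCC)O1 | intermediate (not isolated)
12 | (1S,3R,5R)-1-ethoxy-3-[(8Z,11Z)-heptadeca-8,11-dien-1-yl]-5-hydroxy-2-oxabicyclo[3.3.1]nonan-7-one | CCO[C@@]12CC(=O)C[C@@](O)(C1)C[C@@H](CCCCCCC/C=C\C/C=C\CCCCC)O2 | intermediate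
13 | (5S)-3-ethoxy-5-hydroxy-5-[(2R,10Z,13Z)-2-hydroxynonadeca-10,13-dien-1-yl]cyclohex-2-en-1-one | CCOC1=CC(=O)C[C@](O)(C[C@H](O)CCCCCCC/C=C\C/C=C\CCCCC)C1 | intermediate
14 | (5R)-3-ethoxy-5-[(2R,10Z,13Z)-2-hydroxynonadeca-10,13-dien-1-yl]cyclohex-2-ene-1,5-diol (both C1 epimers) | CCOC1=CC(O)C[C@](O)(C[C@H](O)CCCCCCC/C=C\C/C=C\CCCCC)C1 | intermediate (not isolated)
15 | (5S)-5-hydroxy-5-[(2R,10Z,13Z)-2-hydroxynonadeca-10,13-dien-1-yl]cyclohex-2-en-1-one | O=C1C=CC[C@](O)(C[C@H](O)CCCCCCC/C=C\C/C=C\CCCCC)C1 | intermediate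
16 | (5S)-5-hydroxy-5-[(10Z,13Z)-2-oxononadeca-10,13-dien-1-yl]cyclohex-2-en-1-one | CCCCC/C=C\C/C=C\CCCCCCCC(=O)C[C@@]1(O)CC=CC(=O)C1 | target

**Totals**
Total step count: 9.
Longest linear sequence: 7 steps (steps 2, 3, 4, 6, 7, 8, 9).

**Steps most likely to fail**

1. Step 6 (proposed new method). What may go wrong is ionisation of the tertiary allylic alcohol before the ketene acetal is protonated, hydrolytic capture of the dialkoxycarbenium ion to a lactone, acid-induced isomerisation of the pendant enol ether, or poor facial selectivity in the zinc addition. The fallback uses known chemistry and makes the two bonds in separate steps. It sets out from 8: CH2=CHCH2MgBr (THF, −78 °C) adds 1,2 with the same axial preference, and a buffered aqueous work-up hydrolyses the ketene acetal to the hydroxy lactone (4S,6R)-4-hydroxy-4-(prop-2-en-1-yl)-6-[(8Z,11Z)-heptadeca-8,11-dien-1-yl]oxan-2-one F1. Me(MeO)NH·HCl with Me3Al opens the lactone to the amide (3S,5R,13Z,16Z)-3,5-dihydroxy-N-methoxy-N-methyl-3-(prop-2-en-1-yl)docosa-13,16-dienamide F2. Excess CH2=CHMgBr gives the vinyl ketone (5S,7R,15Z,18Z)-5,7-dihydroxy-5-(prop-2-en-1-yl)tetracosa-1,15,18-trien-3-one F3. Ring-closing metathesis of the two terminal alkenes with the second-generation Grubbs catalyst (CH2Cl2, 40 °C) closes the enone, and the route is rejoined at 15.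

2. Step 4. What may go wrong is an uncatalysed background cyclocondensation of the very electron-rich diene that erodes the enantioselectivity, or hydrolysis of the ketene acetal to an ester. The fallback sets the centre by reduction instead of by C–C bond formation. It sets out from 5: the lithium enolate (LiN(iPr)2, THF, −78 °C) is acylated with commercial linoleoyl chloride to the diketone (13Z,16Z)-1,1-diethoxydocosa-1,13,16-triene-3,5-dione F4. Catalytic CF3CO2H closes it, with loss of ethanol, to 2-ethoxy-6-[(8Z,11Z)-heptadeca-8,11-dien-1-yl]-4H-pyran-4-one F5. An asymmetric copper hydride conjugate reduction of the alkyl-bearing double bond (Cu(OAc)2 cat., (S)-DTBM-SEGPHOS, polymethylhydrosiloxane, t-BuOH, toluene; ligand enantiomer chosen for the (R) product) returns to the route at 8.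

3. Step 8. What may go wrong is acid-promoted loss of the tertiary hydroxyl, that is β-elimination to a cross-conjugated dienone that tautomerises to a phenol, during the hydrolysis. The fallback avoids the acid-driven transposition and removes the β-oxygen by base instead. It sets out from 12: NaBH4 (MeOH, 0 °C) gives the diol (1R,3R,5S)-1-ethoxy-3-[(8Z,11Z)-heptadeca-8,11-dien-1-yl]-2-oxabicyclo[3.3.1]nonane-5,7-diol F6. MsCl and Et3N (CH2Cl2, −20 °C) should sulfonylate only the secondary hydroxyl, giving (1R,3R,5R)-1-ethoxy-3-[(8Z,11Z)-heptadeca-8,11-dien-1-yl]-5-hydroxy-2-oxabicyclo[3.3.1]nonan-7-yl methanesulfonate F7. Pyridinium p-toluenesulfonate in wet acetone opens the bridgehead ketal to the β-mesyloxy ketone, and Et3N then removes the mesylate by E1cB, which returns to the route at 15.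

**Further compounds**
F1 | step 6 | (4S,6R)-4-hydroxy-4-(prop-2-en-1-yl)-6-[(8Z,11Z)-heptadeca-8,11-dien-1-yl]oxan-2-one | O=C1C[C@](O)(CC=C)C[C@@H](CCCCCCC/C=C\C/C=C\CCCCC)O1
F2 | step 6 | (3S,5R,13Z,16Z)-3,5-dihydroxy-N-methoxy-N-methyl-3-(prop-2-en-1-yl)docosa-13,16-dienamide | CON(C)C(=O)C[C@](O)(CC=C)C[C@H](O)CCCCCCC/C=C\C/C=C\CCCCC
F3 | step 6 | (5S,7R,15Z,18Z)-5,7-dihydroxy-5-(prop-2-en-1-yl)tetracosa-1,15,18-trien-3-one | C=CC(=O)C[C@](O)(CC=C)C[C@H](O)CCCCCCC/C=C\C/C=C\CCCCC
F4 | step 4 | (13Z,16Z)-1,1-diethoxydocosa-1,13,16-triene-3,5-dione | CCOC(OCC)=CC(=O)CC(=O)CCCCCCC/C=C\C/C=C\CCCCC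
F5 | step 4 | 2-ethoxy-6-[(8Z,11Z)-heptadeca-8,11-dien-1-yl]-4H-pyran-4-one | CCOC1=CC(=O)C=C(CCCCCCC/C=C\C/C=C\CCCCC)O1
F6 | step 8 | (1R,3R,5S)-1-ethoxy-3-[(8Z,11Z)-heptadeca-8,11-dien-1-yl]-2-oxabicyclo[3.3.1]nonane-5,7-diol (both C7 epimers) | CCO[C@@]12CC(O)C[C@@](O)(C1)C[C@@H](CCCCCCC/C=C\C/C=C\CCCCC)O2
F7 | step 8 | (1R,3R,5R)-1-ethoxy-3-[(8Z,11Z)-heptadeca-8,11-dien-1-yl]-5-hydroxy-2-oxabicyclo[3.3.1]nonan-7-yl methanesulfonate (both C7 epimers) | CCO[C@@]12CC(OS(C)(=O)=O)C[C@@](O)(C1)C[C@@H](CCCCCCC/C=C\C/C=C\CCCCC)O2
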